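**Two runs, one knot.** North-west and north cannot separate charge from temperature, since both changed at once. So look for a number that depends on neither.

the same everywhere: free catalyst 0.076 mol%
- north-west: starting material 28 mM; second substrate 1 equiv; temperature 96 °C; run made earlier
- north: starting material 44 mM; second substrate 1 equiv; temperature 110 °C; run made earlier
- teal: starting material 20 mM; second substrate 1.00 equiv; temperature 90 °C; time 5.0 min
- grey: starting material 20 mM; second substrate 1.00 equiv; temperature 115 °C; time 5.0 min

north-west run (percent of the starting material charged)

| time / min | over-reaction product / % | uncatalysed product / % | target / % | starting material / % |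
|---|---|---|---|---|
| 0.250 | 0 | 0 | 3.7 | 95.4 |
| 0.500 | 1.1 | 0.2 | 7.1 | 91.4 |
| 1.33 | 4.0 | 1.1 | 17.3 | 78.2 |
| 3.00 | 14.8 | 2.4 | 27.9 | 55.6 |

north run (percent of the starting material charged)

| time / s | over-reaction product / % | uncatalysed product / % | target / % | starting material / % |
|---|---|---|---|---|
| 10.0 | 0 | 1.9 | 8.4 | 90.5 |
| 12.0 | 1.6 | 1.3 | 9.2 | 88.4 |
| 30.0 | 4.8 | 2.2 | 19.8 | 73.4 |
| 60.0 | 17.1 | 3.9 | 26.4 | 52.4 |

(standard deviation of a reading: 0.5 percentage points)

* which of these there is most of at the end, counted by the starting material in it, teal (starting material / over-reaction product / uncatalysed product / target)
* which of these there is most of at the end, counted by the starting material in it, grey (starting material / over-reaction product / uncatalysed product / target)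
* how much there is at the end of the one of these that leads, in percent of the starting material charged: teal
* how much there is at the end of the one of these that leads, in percent of the starting material charged: grey

- the numbers in the tables scatter with a standard deviation of 0.5 percentage points

**Main step.** Treat starting material as decaying first-order. Its last readings give 0.196 min⁻¹ in north-west and 0.646 min⁻¹ in north. Assume that at fixed mol% this constant follows the charge. Per unit charge, north is then faster by a factor 2.10; put that on temperature and spread it evenly over the degrees. This gives 0.102 min⁻¹ for teal and 0.383 min⁻¹ for grey. After 5.0 min, this reckoning leaves teal 60.2 % starting material and grey 14.7 %. Teal and grey both lie outside the temperatures of the runs, so treat both figures as rough.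

**Over-reaction.** Now compare rates at one moment. Between the last two readings of each run, divide the gain in over-reaction product by mean target. Divide the gain in over-reaction product plus target by mean starting material. The quotient of these is 1.49 in north-west and 1.77 in north. Time cancels in it, and free catalyst cancels too, on the assumption that both steps are first-order in it. Carry the mean, 1.63, the selectivity factor s: target's loss per unit of target over its making per unit of starting material. Use over making is then s[target]/[starting material], which drifts upward as starting material falls. Integrated, with a the fraction of starting material left, target is (a^s − a)/(1 − s). For teal this gives 26.1 % target, so by this reckoning starting material leads teal. For grey it gives 16.4 % target, which leaves 68.9 % over-reaction product.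

**Uncatalysed leak.** Uncatalysed product took 8.19 % of the spent starting material at north's last reading. Give grey that share, and over-reaction product drops to 61.9 %, still the leader.

**The forecast.** It puts teal at 62 % starting material and grey at 60 % over-reaction product, near my figures but not equal to them, and warns: “Concentration and temperature are confounded”.

**The result.** Teal ends with 59.6 % starting material, and grey with 75.9 % over-reaction product.

    starting material + free catalyst ⇌ catalyst intermediate A (K = 88.0 L mol⁻¹, k = 20000 L mol⁻¹ min⁻¹, Ea = 54.0 kJ mol⁻¹, ΔH = −43.0 kJ mol⁻¹)
    catalyst intermediate B → free catalyst + second product (k = 160 min⁻¹, Ea = 96.0 kJ mol⁻¹)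
    starting material → uncatalysed product (k = 0.00570 min⁻¹, Ea = 126 kJ mol⁻¹)
    free catalyst + target → free catalyst + over-reaction product (k = 23000 L mol⁻¹ min⁻¹, Ea = 55.0 kJ mol⁻¹)
    second substrate + free catalyst ⇌ catalyst intermediate B (K = 68.0 L mol⁻¹, k = 6.00 × 10⁵ L mol⁻¹ min⁻¹, Ea = 31.0 kJ mol⁻¹, ΔH = −90.0 kJ mol⁻¹)
    catalyst intermediate A → free catalyst + target (k = 820 min⁻¹, Ea = 71.0 kJ mol⁻¹)
    (constants at 90 °C)

**Same factor.** Grey's starting material fell further than I reckoned, to 4.48 %, with 90.8 % of its catalyst free against 45.8 % in teal. Put that amount of starting material into the formula with s and it gives 6.11 % target, where grey holds 6.02 %. A repeat of grey at 100 °C keeps 30.5 % starting material, so the formula gives 25.5 % target, and that flask holds 25.9 %.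

All runs stem from a simulated flask with constants of no real substance.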